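Rings: A = hydroquinone-type ring, B = para-phenylene, C = catechol-type ring, D = meta-phenylene. B and C are both 4-alkylphenol units, and the oxygen of B sits on the carbon of C ortho to the C hydroxyl, which is the connectivity an oxidative phenol O–C coupling leaves.
Cuts: first this O(B)–C(ortho of C) ether bond, which opens the 18-membered ring. Then the two CH2–CH2 bridges A–B and D–C (each as a Wittig olefin), and last the O(D)–C(A) ether (SNAr).
Forward: A and D are joined, ring B and then ring C are attached, both olefins are saturated at once, the two phenols are freed, and the macrocycle, the only ring made, closes by oxidation.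
Two bromines on C and two chlorines on B steer that closure. The three halogens left and the ring A methyl ether come off in the last two steps.
Stereochemistry: the target has no stereocentre, and olefin geometry and the one sp3 carbon of the dienone intermediate are erased on the way.

Key step: step 11

Assumption: the Wittig products are carried on as E/Z mixtures and the transient dienone is racemic, so these compounds are drawn without configuration.

Step 1
Reactants: 1 3-hydroxybenzyl alcohol; 2 2-fluoro-5-methoxybenzaldehyde
Product: 3 2-[3-(hydroxymethyl)phenoxy]-5-methoxybenzaldehyde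
Conditions: K2CO3, DMA, 140 °C, N2
Reagents that add atoms: none
Why: SNAr, in which the ortho formyl group stabilises the Meisenheimer adduct at the C–F carbon and carbonate deprotonates only the phenol of 1, so the benzylic hydroxyl stays free.

Step 2
Reactants: 4 3,5-dichloro-4-hydroxybenzaldehyde
Product: 5 4-(benzyloxy)-3,5-dichlorobenzaldehyde
Conditions: BnBr, K2CO3, DMF, 60 °C
Reagents that add atoms: benzyl bromide, BrCc1ccccc1
Why: Williamson ether synthesis on an acidic, hindered phenoxide; benzyl is chosen because it withstands ylides, borohydride, PPh3·HBr and diimide and can later be removed without touching an aryl methyl ether or a carbon–halogen bond.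

Step 3
Reactants: 5 4-(benzyloxy)-3,5-dichlorobenzaldehyde
Product: 6 [4-(benzyloxy)-3,5-dichlorophenyl]methanol
Conditions: NaBH4, MeOH–THF, 0 °C
Reagents that add atoms: none
Why: Borohydride reduction of an aromatic aldehyde, which leaves aryl chlorides and the benzyl ether alone.

Step 4
Reactants: 6 [4-(benzyloxy)-3,5-dichlorophenyl]methanol
Product: 7 [4-(benzyloxy)-3,5-dichlorobenzyl]triphenylphosphonium bromide
Conditions: PPh3·HBr, MeCN, reflux
Reagents that add atoms: triphenylphosphine hydrobromide, [Br-].c1ccc(cc1)[PH+](c1ccccc1)c1ccccc1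
Why: Direct conversion of a benzylic alcohol into its phosphonium salt (acid-promoted substitution through the benzylic bromide), a standard entry to Wittig salts in bibenzyl chemistry that tolerates aryl benzyl ethers.

Step 5
Reactants: 7 [4-(benzyloxy)-3,5-dichlorobenzyl]triphenylphosphonium bromide; 3 2-[3-(hydroxymethyl)phenoxy]-5-methoxybenzaldehyde
Product: 9 (3-{2-[2-(4-benzyloxy-3,5-dichlorophenyl)ethenyl]-4-methoxyphenoxy}phenyl)methanol (E/Z mixture), via phosphorane 8 (not isolated)
Conditions: KOt-Bu, THF, 0 °C; then 3, 0 °C to rt
Reagents that add atoms: none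
Why: Wittig olefination with a semistabilised benzylic ylide that is too weak a base to be quenched by the free benzylic alcohol of 3, and whose E/Z outcome is irrelevant because step 9 saturates the bond.

Step 6
Reactants: 9 (3-{2-[2-(4-benzyloxy-3,5-dichlorophenyl)ethenyl]-4-methoxyphenoxy}phenyl)methanol
Product: 10 (3-{2-[2-(4-benzyloxy-3,5-dichlorophenyl)ethenyl]-4-methoxyphenoxy}benzyl)triphenylphosphonium bromide
Conditions: PPh3·HBr, MeCN, reflux
Reagents that add atoms: triphenylphosphine hydrobromide, [Br-].c1ccc(cc1)[PH+](c1ccccc1)c1ccccc1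
Why: The same alcohol-to-phosphonium substitution as in step 4, under acidity too weak to protonate the stilbene or to cleave the aryl ethers.

Step 7
Reactants: 11 3,5-dibromo-4-hydroxybenzaldehyde
Product: 12 4-(benzyloxy)-3,5-dibromobenzaldehyde
Conditions: BnBr, K2CO3, DMF, 60 °C
Reagents that add atoms: benzyl bromide, BrCc1ccccc1
Why: Williamson ether synthesis, needed because the free phenoxide would deactivate the para aldehyde towards the ylide of the next step.

Step 8
Reactants: 10 (3-{2-[2-(4-benzyloxy-3,5-dichlorophenyl)ethenyl]-4-methoxyphenoxy}benzyl)triphenylphosphonium bromide; 12 4-(benzyloxy)-3,5-dibromobenzaldehyde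
Product: 14 bis-stilbene 2-benzyloxy-1,3-dibromo-5-[2-(3-{2-[2-(4-benzyloxy-3,5-dichlorophenyl)ethenyl]-4-methoxyphenoxy}phenyl)ethenyl]benzene (olefin isomer mixture), via phosphorane 13 (not isolated)
Conditions: KOt-Bu, THF, 0 °C; then 12, 0 °C to rt
Reagents that add atoms: none
Why: Wittig olefination of an electron-poor and therefore reactive aldehyde, with the base consumed in forming 13 before 12 is added, so the aryl bromides never meet free alkoxide.

Step 9
Reactants: 14 bis-stilbene
Product: 15 2-benzyloxy-1,3-dibromo-5-[2-(3-{2-[2-(4-benzyloxy-3,5-dichlorophenyl)ethyl]-4-methoxyphenoxy}phenyl)ethyl]benzene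
Conditions: TsNHNH2 (excess, in portions), NaOAc, THF–H2O, reflux
Reagents that add atoms: none
Why: Diimide reduction transfers two hydrogens in a concerted way to both C=C bonds only and, unlike hydrogenation over palladium, spares C–Br, C–Cl and O–benzyl bonds.

Step 10
Reactants: 15 saturated dibenzyl ether
Product: 16 seco bisphenol 2,6-dibromo-4-[2-(3-{2-[2-(3,5-dichloro-4-hydroxyphenyl)ethyl]-4-methoxyphenoxy}phenyl)ethyl]phenol
Conditions: BCl3, pentamethylbenzene, CH2Cl2, −78 to −20 °C; then H2O
Reagents that add atoms: none
Why: Lewis-acid debenzylation with a cation scavenger, in which BCl3 ionises the benzyl–oxygen bonds (helped by the good dihalophenoxide leaving groups), pentamethylbenzene takes up the benzyl cation by Friedel–Crafts alkylation, and the unchelated aryl methyl ether is not cleaved at low temperature.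

Step 11
Reactants: 16 seco bisphenol
Product: 18 trihalogenated 18-membered macrocycle (ring A methyl ether; ring B 3,5-dichloro flanking the new ether oxygen; ring C free phenol flanked by that aryloxy group on one side, by one bromine on the other), via bromodienone 17 (not isolated)
Conditions: Tl(NO3)3·3H2O (2.5 equiv), MeOH–THF 4:1, about 1 mM, slow addition of 16, −20 to 0 °C; concentrate; Zn dust, AcOH, rt
Reagents that add atoms: none
Why: Trivalent thallium binds as an aryloxide to the phenol that is easier to oxidise, the 2,6-dibromophenol of ring C, and leaves as monovalent thallium, so that ring C becomes a phenoxenium equivalent; the ring B hydroxyl oxygen adds to one of its bromine-bearing ortho carbons to give bromodienone 17, and zinc in acetic acid then reduces the C–Br bond next to the carbonyl, which rearomatises ring C to the free phenol of 18. The closest known reaction type is exactly this Tl(NO3)3 macrocyclisation of pairs of ortho,ortho'-dihalogenated 4-alkylphenols to cyclic diaryl ethers with reductive work-up, established on isodityrosine-type cyclic peptides. The one ring closed is the 18-membered macrocycle, formally by 18-exo-trig attack of oxygen on the C(Br)=C(O–Tl) unit of ring C, a size at which no stereoelectronic limit applies and only dilution near 1 mM is needed against oligomers. The C(Br)(OAr) carbon of 17 is the only new stereocentre, it forms racemic without any control element and disappears on rearomatisation. Two selectivities are needed: the direction oxygen of B onto carbon of C (the reverse would give an isomeric ring of the same size) follows from bromine on C against chlorine on B, since the dibromophenol has the lower oxidation potential and the weaker carbon–halogen bond, and O–C instead of C–C coupling follows from a halogen on all four ortho carbons and a chain on both para carbons. Methanol adding at the para carbon of oxidised ring C only gives a quinol methyl ether that the zinc step returns to the phenol, and ring A, which has no O–H, cannot form a thallium aryloxide.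

Step 12
Reactants: 18 trihalogenated macrocycle
Product: 19 halogen-free macrocycle, ring A methyl ether, ring C free phenol
Conditions: H2 (1 atm), 10% Pd/C, NaOAc, MeOH–EtOAc, rt
Reagents that add atoms: none
Why: Catalytic hydrodehalogenation, in which zerovalent palladium inserts into the C–Br and then the C–Cl bonds, hydrogen replaces each halogen and acetate takes up the acid, while diaryl ethers, the methyl ether and the saturated bridges are inert.

Step 13
Reactants: 19 macrocyclic methyl ether
Product: 20 target CNP0135015.0
Conditions: BBr3, CH2Cl2, −78 °C to rt; then H2O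
Reagents that add atoms: none
Why: Lewis-acid demethylation of an aryl methyl ether (bromide attacks the methyl group of the boron-complexed ether), the usual last step for bis(bibenzyl)s because diaryl ethers are not cleaved.

Compound list
1 | 3-hydroxybenzyl alcohol | OCc1cccc(O)c1 | starting material
2 | 2-fluoro-5-methoxybenzaldehyde | COc1ccc(F)c(C=O)c1 | starting material
3 | 2-[3-(hydroxymethyl)phenoxy]-5-methoxybenzaldehyde | COc1ccc(Oc2cccc(CO)c2)c(C=O)c1 | intermediate
4 | 3,5-dichloro-4-hydroxybenzaldehyde | O=Cc1cc(Cl)c(O)c(Cl)c1 | starting material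
5 | 4-(benzyloxy)-3,5-dichlorobenzaldehyde | O=Cc1cc(Cl)c(OCc2ccccc2)c(Cl)c1 | intermediate
6 | [4-(benzyloxy)-3,5-dichlorophenyl]methanol | OCc1cc(Cl)c(OCc2ccccc2)c(Cl)c1 | intermediate
7 | [4-(benzyloxy)-3,5-dichlorobenzyl]triphenylphosphonium bromide | [Br-].Clc1cc(C[P+](c2ccccc2)(c2ccccc2)c2ccccc2)cc(Cl)c1OCc1ccccc1 | intermediate
8 | [4-(benzyloxy)-3,5-dichlorobenzylidene]triphenylphosphorane, formed in the flask | Clc1cc(C=P(c2ccccc2)(c2ccccc2)c2ccccc2)cc(Cl)c1OCc1ccccc1 | intermediate
9 | (3-{2-[2-(4-benzyloxy-3,5-dichlorophenyl)ethenyl]-4-methoxyphenoxy}phenyl)methanol, E/Z mixture | COc1ccc(Oc2cccc(CO)c2)c(c1)C=Cc1cc(Cl)c(OCc2ccccc2)c(Cl)c1 | intermediate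
10 | (3-{2-[2-(4-benzyloxy-3,5-dichlorophenyl)ethenyl]-4-methoxyphenoxy}benzyl)triphenylphosphonium bromide, E/Z mixture | [Br-].COc1ccc(Oc2cccc(C[P+](c3ccccc3)(c3ccccc3)c3ccccc3)c2)c(c1)C=Cc1cc(Cl)c(OCc2ccccc2)c(Cl)c1 | intermediate
11 | 3,5-dibromo-4-hydroxybenzaldehyde | O=Cc1cc(Br)c(O)c(Br)c1 | starting material
12 | 4-(benzyloxy)-3,5-dibromobenzaldehyde | O=Cc1cc(Br)c(OCc2ccccc2)c(Br)c1 | intermediate
13 | benzylidene(triphenyl)phosphorane derived from 10, formed in the flask | COc1ccc(Oc2cccc(C=P(c3ccccc3)(c3ccccc3)c3ccccc3)c2)c(c1)C=Cc1cc(Cl)c(OCc2ccccc2)c(Cl)c1 | intermediate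
14 | bis-stilbene with benzyl-protected dibromophenol (ring C) and dichlorophenol (ring B), olefin isomer mixture | COc1ccc(Oc2cccc(C=Cc3cc(Br)c(OCc4ccccc4)c(Br)c3)c2)c(c1)C=Cc1cc(Cl)c(OCc2ccccc2)c(Cl)c1 | intermediate
15 | saturated bis(bibenzyl) dibenzyl ether | COc1ccc(Oc2cccc(CCc3cc(Br)c(OCc4ccccc4)c(Br)c3)c2)c(c1)CCc1cc(Cl)c(OCc2ccccc2)c(Cl)c1 | intermediate
16 | seco bisphenol, 2,6-dibromo-4-[2-(3-{2-[2-(3,5-dichloro-4-hydroxyphenyl)ethyl]-4-methoxyphenoxy}phenyl)ethyl]phenol | COc1ccc(Oc2cccc(CCc3cc(Br)c(O)c(Br)c3)c2)c(c1)CCc1cc(Cl)c(O)c(Cl)c1 | intermediate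
17 | macrocyclic bromodienone, ring C as 6-aryloxy-2,6-dibromo-4-alkylcyclohexa-2,4-dien-1-one, racemic, formed in the flask | COc1ccc2c(c1)CCc1cc(Cl)c(c(Cl)c1)OC1(Br)C=C(C=C(Br)C1=O)CCc1cccc(c1)O2 | intermediate
18 | trihalogenated 18-membered macrocycle with free ring C hydroxyl | COc1ccc2c(c1)CCc1cc(Cl)c(c(Cl)c1)Oc1cc(cc(Br)c1O)CCc1cccc(c1)O2 | intermediate
19 | halogen-free macrocycle, ring A methyl ether | COc1ccc2c(c1)CCc1ccc(cc1)Oc1cc(ccc1O)CCc1cccc(c1)O2 | intermediate
20 | CNP0135015.0, macrocyclic bis(bibenzyl) with hydroxyls on rings A and C | Oc1ccc2c(c1)CCc1ccc(cc1)Oc1cc(ccc1O)CCc1cccc(c1)O2 | target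

Total step count: 13. Longest linear sequence: 11 steps (4 to 20 through steps 2, 3, 4, 5, 6, 8, 9, 10, 11, 12 and 13).

Steps most likely to fail

Step 11. Several things could defeat the closure:
- Methanol or a second molecule may intercept oxidised ring C before the distant ring B hydroxyl reaches it.
- The electron-rich ring A may be oxidised.
- The direction of coupling may erode.

The fallback gives up oxidation and closes the same O(B)–C(C) bond by a copper-catalysed Ullmann macrocyclisation of a seco compound that carries a single bromine. It sets out from 3 and returns at 20. Commercial (4-benzyloxybenzyl)triphenylphosphonium chloride is deprotonated with KOt-Bu in THF to the ylide F1, which with 3 should give the stilbene alcohol F2. PPh3·HBr in refluxing MeCN turns this into the phosphonium bromide F3, whose ylide F4 (KOt-Bu, THF) is condensed with commercial 3-bromo-4-methoxybenzaldehyde to the bis-stilbene F5. Diimide (TsNHNH2, NaOAc) gives the saturated aryl bromide F6, and BCl3 with pentamethylbenzene frees the ring B hydroxyl in the bromo phenol F7. CuI, N,N-dimethylglycine and Cs2CO3 in dilute dioxane at 100 °C then close the ring to the macrocyclic dimethyl ether F8. BBr3 cleaves both methyl ethers and delivers 20.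

Step 12. Dechlorination may stall, because both C–Cl bonds flank the diaryl ether oxygen inside the macrocycle and are hard to bring to the catalyst surface, and halide build-up slows the catalyst further. The fallback reverses the last two operations and replaces heterogeneous catalysis by a dissolving-metal reduction of a water-soluble phenolate. It sets out from 18 and returns at 20. BBr3 in CH2Cl2 gives the trihalogenated bisphenol F9, which dissolves as its bis-phenolate in aqueous NaOH–MeOH and is dehalogenated there by Ni–Al alloy, a known way to strip chlorine and bromine from halophenols, to give 20 directly.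

Step 1. The methoxy group para to fluorine slows the addition step, and at the temperature then needed the aldehyde may degrade by base-induced disproportionation or by hydride transfer from the benzylic alcohol. The fallback changes the bond-forming mechanism to a copper-catalysed Ullmann-type O-arylation. It sets out from 1, which is coupled with commercial 2-bromo-5-methoxybenzaldehyde (CuI, N,N-dimethylglycine, Cs2CO3, dioxane, 90 °C), the ortho formyl group assisting the copper insertion, and it returns at 3 without any new compound.

Further compounds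
F1 | step 11 | (4-benzyloxybenzylidene)triphenylphosphorane | c1ccc(cc1)COc1ccc(C=P(c2ccccc2)(c2ccccc2)c2ccccc2)cc1
F2 | step 11 | (3-{2-[2-(4-benzyloxyphenyl)ethenyl]-4-methoxyphenoxy}phenyl)methanol, E/Z mixture | COc1ccc(Oc2cccc(CO)c2)c(c1)C=Cc1ccc(OCc2ccccc2)cc1
F3 | step 11 | (3-{2-[2-(4-benzyloxyphenyl)ethenyl]-4-methoxyphenoxy}benzyl)triphenylphosphonium bromide | [Br-].COc1ccc(Oc2cccc(C[P+](c3ccccc3)(c3ccccc3)c3ccccc3)c2)c(c1)C=Cc1ccc(OCc2ccccc2)cc1
F4 | step 11 | benzylidene(triphenyl)phosphorane derived from F3 | COc1ccc(Oc2cccc(C=P(c3ccccc3)(c3ccccc3)c3ccccc3)c2)c(c1)C=Cc1ccc(OCc2ccccc2)cc1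
F5 | step 11 | bis-stilbene with 3-bromo-4-methoxyphenyl ring C and 4-benzyloxyphenyl ring B, olefin isomer mixture | COc1ccc(Oc2cccc(C=Cc3ccc(OC)c(Br)c3)c2)c(c1)C=Cc1ccc(OCc2ccccc2)cc1
F6 | step 11 | saturated bis(bibenzyl) aryl bromide, ring B benzyl ether | COc1ccc(Oc2cccc(CCc3ccc(OC)c(Br)c3)c2)c(c1)CCc1ccc(OCc2ccccc2)cc1
F7 | step 11 | 4-[2-(2-{3-[2-(3-bromo-4-methoxyphenyl)ethyl]phenoxy}-5-methoxyphenyl)ethyl]phenol | COc1ccc(Oc2cccc(CCc3ccc(OC)c(Br)c3)c2)c(c1)CCc1ccc(O)cc1
F8 | step 11 | macrocycle with methyl ethers on rings A and C | COc1ccc2c(c1)CCc1ccc(cc1)Oc1cc(ccc1OC)CCc1cccc(c1)O2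
F9 | step 12 | trihalogenated macrocycle with free hydroxyls on rings A and C | Oc1ccc2c(c1)CCc1cc(Cl)c(c(Cl)c1)Oc1cc(cc(Br)c1O)CCc1cccc(c1)O2
F0 | step 1 | none | none
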